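Temperature caught my eye first in the earlier runs: the noon flask at 25 °C started with [D] at 0.0238 M and the dawn flask at 75 °C with 0.0950 M, yet X levelled at nearly the same share of Q, 58.3% against 59.8%.

| flask | Q | D | L | temperature | remark | time |
|---|---|---|---|---|---|---|
| spring | 0.050 M | 0.47 equiv | 4 equiv | 25 °C | run made earlier |  |
| dawn | 0.050 M | 1.9 equiv | 4 equiv | 75 °C | run made earlier |  |
| noon | 0.025 M | 0.95 equiv | 4 equiv | 25 °C | run made earlier |  |
| Thursday's | 0.050 M | 0.950 equiv | 4.00 equiv | 120 °C |  | 12 h |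
| Sunday's | 0.050 M | 0.950 equiv | 4.00 equiv | 60 °C |  | 12 h |
| Monday's | 0.050 M | 0.950 equiv | 4.00 equiv | 90 °C |  | 12 h |
| Saturday's | 0.050 M | 0.950 equiv | 4.00 equiv | 30 °C |  | 12 h |

| run | time / h | X / % | E / % |
|---|---|---|---|
| spring | 60.0 | 22.5 | 2.8 |
| spring | 144 | 35.6 | 4.8 |
| spring | 288 | 41.1 | 7.2 |
| spring | 480 | 42.8 | 8.3 |
| spring | 720 | 43.4 | 7.8 |
| spring | 960 | 43.0 | 8.3 |
| spring | 1200 | 43.1 | 8.9 |
| dawn | 8.00 | 59.7 | 2.1 |
| dawn | 12.0 | 59.6 | 2.2 |
| dawn | 20.0 | 59.9 | 2.3 |
| dawn | 25.0 | 59.8 | 2.1 |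
| dawn | 40.0 | 59.7 | 1.6 |
| dawn | 60.0 | 59.5 | 1.8 |
| dawn | 96.0 | 59.2 | 2.2 |
| noon | 240 | 52.7 | 3.2 |
| noon | 480 | 58.5 | 3.4 |
| noon | 720 | 58.6 | 2.5 |
| noon | 960 | 57.9 | 3.3 |
| noon | 1200 | 58.1 | 3.1 |

(readings scatter by 0.3 percentage points)

- a reading or a percentage of X counts all its forms, free or not

1. the best flask by share of X in all that became X or E or G; "all alike" if 1.5 percentage points covers them all (Thursday's / Sunday's / Monday's / Saturday's / all alike)
2. share of X in all that became X or E or G, Thursday's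
3. share of X in all that became X or E or G, Sunday's
4. share of X in all that became X or E or G, Monday's
5. share of X in all that became X or E or G, Saturday's

I pictured Q draining through a fork. One outlet gives X, costs one D and runs in proportion to [D]. The other gives unseen G, which I took as the Q not found as X or E. I defined β as the rate to X over the rate to G, per unit of [D], a selectivity factor. Since [D] falls as X forms, ln([D] at start / [D] at end) = β[G].

With E at 3.07%, noon's plateau gave the split constant β = 98.4 M⁻¹ at 25 °C. Dawn's gave 19.8 M⁻¹ at 75 °C. I took ln β as straight in 1/T, with slope 3320 K.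

Spring's rise gave a time constant of 81.3 h at 25 °C, so I put Saturday's conversion in 12 h at 13.7%, a low figure for a warmer flask. The other three I assumed fully converted, which for Sunday's was unproven.

My first round used the starting [D], giving the share β[D]/(1 + β[D]). But D is consumed, so I put that answer back, took the mean [D] over the run, went round once more and removed noon's share of E.

| Flask | β | First round | Second round |
|---|---|---|---|
| Thursday's | 6.65 M⁻¹ | 24.0% | 21.0% |
| Sunday's | 30.5 M⁻¹ | 59.2% | 48.4% |
| Monday's | 13.4 M⁻¹ | 38.8% | 32.5% |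
| Saturday's | 81.8 M⁻¹ | 79.5% | 76.1% |

So my reckoning put Saturday's first.

The forecast said all alike, with 59%, 59%, 59.2% and 58.5% for Thursday's, Sunday's, Monday's and Saturday's: “The X:G split therefore looks fixed, about 60:38, and nearly independent of temperature and D.”

The simulation gave Saturday's as best, with 21.0%, 48.9%, 32.9% and 76.0% in the same order.

    Q → Z (k = 0.580 h⁻¹, Ea = 99.0 kJ mol⁻¹)
    Z → G (k = 2.50 h⁻¹, Ea = 91.0 kJ mol⁻¹)
    L + X ⇌ J, settled at all times (K = 81.0 M⁻¹, ΔH = −25.0 kJ mol⁻¹)
    D + Z → X (k = 76.0 M⁻¹ h⁻¹, Ea = 63.0 kJ mol⁻¹)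
    L + Z → E (k = 1.00 M⁻¹ h⁻¹, Ea = 71.0 kJ mol⁻¹)
    (constants at 60 °C)

The forecast and the flasks parted on temperature: the flasks' share went down from 76.0% at 30 °C to 21.0% at 120 °C, and my β went down from 81.8 M⁻¹ to 6.65 M⁻¹ over the same span. For the neighbouring flask, Thursday's with 3.80 equiv of D, my β at 120 °C stays 6.65 M⁻¹. The first round gives 55.8%, and the second gives 52.3%. That flask gave 52.8%, with J counted in X, and G stood at 46.0% against Thursday's 77.0%.

Readings and results come from a simulation with made-up constants; the scatter is artificial.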